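**Retrosynthetic overview**
1. End game: remove the O16 silyl group, semireduce C3≡C4, epoxidise C11=C20 under 12‑OH direction, reduce the C9 and C12 ketones together (the acetyl group moves from O8 to O9), and methylenate C11.
2. The ten‑membered ring closes last, at C6–C7. A carboxyl group on C7 leaves as CO2 in a nickel‑electrocatalytic coupling with the C6 vinyl bromide.
3. C2–C3 comes from a Felkin‑controlled zinc acetylide addition. O13 and O14 come from OsO4 on the ring A enone.
4. Ring A comes from a Diels–Alder reaction of an aminosiloxydiene with an (E)‑enedione aldehyde. C9–C10 comes from a Stille acylation.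
5. The lactone ring and C8 are bought in (−)‑garcinia acid, and C18 is added by dianion alkylation. Ring order: lactone (bought), ring A, ten‑membered ring, epoxide.

Assumptions: atom labels C1–C20 follow briarane numbering of the target, and "C7‑carboxyl" is the carbon later lost as CO2. (−)‑Garcinia acid, the γ‑lactone of (2S,3S)‑hydroxycitric acid and a bulk nutraceutical, is taken as a commercial chiral starting material.

**Arm for C10–C1–C2 (steps 1–2)**

Step 1
Reactants: 1 methacrolein
Product: 3 (E)-3-bromo-2-methylprop-2-enal, via 2,3-dibromo-2-methylpropanal 2 (not isolated)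
Conditions: Br2, CH2Cl2, −78 to 0 °C; then Et3N, 0 °C to rt
Reagents that add atoms: bromine BrBr
Why: Alkene bromination followed by E2 dehydrobromination removes the tertiary bromide, and Br ends trans to CHO in the less crowded (E)‑bromoenal.

Step 2
Reactants: 3 (E)-3-bromo-2-methylprop-2-enal
Product: 4 (E)-2-methyl-3-(tributylstannyl)prop-2-enal
Conditions: (Bu3Sn)2, Pd(PPh3)4 (5 mol %), toluene, 80 °C
Reagents that add atoms: hexabutylditin CCCC[Sn](CCCC)(CCCC)[Sn](CCCC)(CCCC)CCCC
Why: Palladium‑catalysed stannylation of a vinyl bromide (Stille–Kelly type) keeps the alkene geometry and tolerates the aldehyde.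

**Arm for C3–C6/C16 (steps 3–6)**

Step 3
Reactants: 5 2-bromoprop-2-en-1-ol; 6 ethynyltrimethylsilane
Product: 7 2-methylidene-4-(trimethylsilyl)but-3-yn-1-ol
Conditions: PdCl2(PPh3)2 (2 mol %), CuI (4 mol %), Et3N, rt
Reagents that add atoms: none
Why: Sonogashira coupling of a 2‑bromoalkene forms the C4–C5 bond.

Step 4
Reactants: 7 2-methylidene-4-(trimethylsilyl)but-3-yn-1-ol
Product: 8 tert-butyldimethylsilyl ether of 7
Conditions: TBSCl, imidazole, CH2Cl2, rt
Reagents that add atoms: tert-butyldimethylsilyl chloride CC(C)(C)[Si](C)(C)Cl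
Why: Standard silylation; this is the only protecting group carried to the last step.

Step 5
Reactants: 8 tert-butyldimethylsilyl ether of 7
Product: 10 (E)-bromoenyne with C3 silylated, via alkene dibromide 9 (not isolated)
Conditions: Br2, CH2Cl2, −78 °C; then DBU, 0 °C to rt
Reagents that add atoms: bromine BrBr
Why: Bromination and dehydrobromination; anti elimination places Br trans to the bulky CH2OTBS and cis to the slim alkynyl group, which is the ring‑cis C5=C6 geometry.

Step 6
Reactants: 10 (E)-bromoenyne with C3 silylated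
Product: 11 (E)-bromoenyne with free terminal alkyne
Conditions: K2CO3 (10 mol %), MeOH, 0 °C
Reagents that add atoms: none
Why: Selective protodesilylation of the alkynyl silane; the silyl ether and the vinyl bromide are inert.

**Main line (steps 7–22)**

Step 7
Reactants: 12 (−)-garcinia acid
Product: 13 dimethyl (2S,3S)-3-hydroxy-5-oxooxolane-2,3-dicarboxylate
Conditions: MeOH, H2SO4 (cat.), reflux; toluene azeotrope to re‑close the lactone
Reagents that add atoms: methanol CO
Why: Fischer esterification; C8 (bought) and the temporary C7 centre are not touched.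

Step 8
Reactants: 13 dimethyl (2S,3S)-3-hydroxy-5-oxooxolane-2,3-dicarboxylate
Product: 14 dimethyl (2S,3S,4R)-3-hydroxy-4-methyl-5-oxooxolane-2,3-dicarboxylate
Conditions: LiHMDS (2.2 equiv), THF, −78 °C; MeI, −78 to −40 °C; AcOH quench
Reagents that add atoms: iodomethane CI
Why: Fráter–Seebach‑type alkylation of the alkoxide–enolate dianion; the accessible C17 methylene is deprotonated, the alkoxide blocks β‑elimination, and MeI enters anti to the two cis ester groups, so C18 is cis to the 8‑OH (also the thermodynamic epimer).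

Step 9
Reactants: 14 dimethyl (2S,3S,4R)-3-hydroxy-4-methyl-5-oxooxolane-2,3-dicarboxylate
Product: 15 (2S,3S,4R)-3-hydroxy-4-methyl-5-oxooxolane-2,3-dicarboxylic acid
Conditions: LiOH, THF/H2O, 45 °C; then HCl to pH 1, concentrate
Reagents that add atoms: lithium hydroxide [Li+].[OH-]
Why: Saponification followed by acid‑induced relactonisation; no centre is enolisable as the carboxylate.

Step 10
Reactants: 15 (2S,3S,4R)-3-hydroxy-4-methyl-5-oxooxolane-2,3-dicarboxylic acid
Product: 16 O8-acetyl cyclic anhydride of 15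
Conditions: AcCl, reflux
Reagents that add atoms: acetyl chloride CC(=O)Cl
Why: The two cis carboxyl groups close to a five‑membered anhydride while the tertiary OH is acetylated; this acetyl group is the future 9‑OAc.

Step 11
Reactants: 16 O8-acetyl cyclic anhydride of 15
Product: 17 C7-carboxyl tert-butyl ester with free C9 acid
Conditions: tBuOH, DMAP (10 mol %), toluene, 60 °C
Reagents that add atoms: tert-butanol CC(C)(C)O
Why: Regioselective alcoholysis of an unsymmetrical anhydride at the carbonyl on the tertiary carbon, which leaves the hindered C9 acid free.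

Step 12
Reactants: 17 C7-carboxyl tert-butyl ester with free C9 acid; 4 (E)-2-methyl-3-(tributylstannyl)prop-2-enal
Product: 19 (E)-enedione aldehyde, via C9 acid chloride 18 (not isolated)
Conditions: 1-chloro-N,N,2-trimethylprop-1-en-1-amine, CH2Cl2, 0 °C; then 4, Pd2(dba)3 (2.5 mol %), P(2-furyl)3, THF, 40 °C
Reagents that add atoms: none
Why: Neutral acid chloride formation followed by Stille acylation builds C9–C10 with retention of the E geometry (C2 trans to C9).

Step 13
Reactants: 19 (E)-enedione aldehyde; 20 (E)-3-(tert-butyldimethylsilyloxy)-N,N-dimethylbuta-1,3-dien-1-amine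
Product: 22 ring A enone with C2 aldehyde plus free C7-carboxyl, via aminosiloxy cycloadduct 21 (not isolated)
Conditions: 20 (1.3 equiv), toluene, −40 °C to rt; then CF3CO2H, CH2Cl2, 0 °C to rt
Reagents that add atoms: none
Why: In this normal‑demand Diels–Alder reaction the nucleophilic CH2 terminus bonds to the unsubstituted C10 (β to the aldehyde); the tert‑butyl ester is expected to screen the inner face of the dipole‑minimised rotamer (C9=O eclipsing C8–C17), so the diene adds to the outer face and sets C1, the E alkene gives C2 trans to C9, and acid then unmasks the enone and cleaves the tert‑butyl ester in the same pot.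

Step 14
Reactants: 22 ring A enone with C2 aldehyde plus free C7-carboxyl; 11 (E)-bromoenyne with free terminal alkyne
Product: 23 C2 propargylic alcohol
Conditions: 11 (1.3 equiv), Zn(OTf)2, Et3N, toluene, 23 °C
Reagents that add atoms: none
Why: The zinc acetylide addition is aldehyde‑selective over both ketones, and Felkin–Anh attack anti to the C10 branch of the quaternary C1 gives the 2R carbinol.

Step 15
Reactants: 23 C2 propargylic alcohol
Product: 24 13α,14α-diol
Conditions: OsO4 (5 mol %), NMO, citric acid, tBuOH/acetone/H2O, rt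
Reagents that add atoms: N-methylmorpholine N-oxide C[N+]1([O-])CCOCC1; water O
Why: Upjohn dihydroxylation of the only reactive alkene (the bromoenyne is deactivated); OsO4 adds anti to the axial C15 methyl next to C14, giving the cis α,α‑diol.

Step 16
Reactants: 24 13α,14α-diol
Product: 25 2,13-diacetate with free 14-OH
Conditions: Ac2O (2.3 equiv), pyridine, CH2Cl2, 0 °C; aqueous work‑up
Reagents that add atoms: acetic anhydride CC(=O)OC(C)=O
Why: Rate‑controlled acylation; the propargylic O2 and the equatorial α‑ketol O13 react, while the axial neopentyl 14‑OH does not.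

Step 17
Reactants: 25 2,13-diacetate with free 14-OH
Product: 27 ten-membered enyne macrocycle, via N-acyloxyphthalimide ester 26 (not isolated)
Conditions: N-hydroxyphthalimide, DIC, DMAP (5 mol %), CH2Cl2, rt; then slow addition to NiCl2(dme) (20 mol %), 2,2'-bipyridine (20 mol %), AgNO3 (30 mol %), DMF (2 mM final), (+)Mg/(−)RVC, undivided cell, 4 mA, rt
Reagents that add atoms: none
Why: Proposed new method: an intramolecular nickel‑electrocatalytic decarboxylative alkenylation. Cathodically formed low‑valent nickel inserts into the C6–Br bond with retention, and monovalent nickel or the silver‑coated cathode reduces the phthalimide ester, which loses CO2 to give the planar α‑acyloxy C7 radical. Capture at divalent alkenylnickel gives trivalent nickel, and reductive elimination closes C6–C7 on the face anti to the C9 acyl branch, giving the trans‑fused 7S lactone. The working potential lies above that needed to reduce the ketones or α‑acetoxy ketones. The closest known reaction is the intermolecular nickel‑electrocatalytic coupling of redox‑active esters with alkenyl halides, including the trans‑selective coupling of cyclic α‑oxy radicals; it has not been shown for closing a medium carbocycle.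

Step 18
Reactants: 27 ten-membered enyne macrocycle
Product: 28 C11 exo-methylene ketone
Conditions: (CH2O)n, diisopropylammonium trifluoroacetate, CF3CO2H (10 mol %), THF, 60 °C
Reagents that add atoms: formaldehyde C=O
Why: Mannich‑type α‑methylenation; only C11 carries the two α‑hydrogens needed for addition and elimination, so C20 is installed regioselectively.

Step 19
Reactants: 28 C11 exo-methylene ketone
Product: 30 9-acetate 8,12,14-triol, via 9,12-diol 8-acetate 29 (not isolated)
Conditions: NaBH4, CeCl3·7H2O, MeOH/THF, −78 to −20 °C; then imidazole (cat.), rt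
Reagents that add atoms: none
Why: Luche 1,2‑reduction; at C12 the axial 14α‑OH blocks axial attack, so hydride enters equatorially and gives the axial 12α‑OH, and at C9 Felkin–Anh attack anti to the C1 branch gives 9S, after which a 1,2‑acyl shift moves the strained tertiary acetate from O8 to the new O9.

Step 20
Reactants: 30 9-acetate 8,12,14-triol
Product: 31 11,20-epoxide
Conditions: VO(acac)2 (5 mol %), tBuOOH, CH2Cl2, 0 °C
Reagents that add atoms: tert-butyl hydroperoxide CC(C)(C)OO
Why: Hydroxyl‑directed vanadium epoxidation; the axial 12α‑OH delivers oxygen to the α face of C11=C20, which is also the face away from the axial C15 methyl.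

Step 21
Reactants: 31 11,20-epoxide
Product: 32 (3Z,5E)-diene silyl ether
Conditions: H2 (1 atm), Pd on CaCO3 poisoned with Pb(OAc)2, quinoline, EtOAc, rt
Reagents that add atoms: none
Why: Lindlar‑type syn semihydrogenation of the cyclic enyne gives the 3Z alkene, and no other reducible alkene remains.

Step 22
Reactants: 32 (3Z,5E)-diene silyl ether
Product: 33 juncin Q
Conditions: Et3N·3HF, MeCN, 0 °C to rt
Reagents that add atoms: none
Why: Mild, nearly neutral fluoride desilylation frees the 16‑OH without acetyl migration or epoxide opening.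

**Compound list**
1 | methacrolein | CC(=C)C=O | starting material
2 | 2,3-dibromo-2-methylpropanal | CC(Br)(CBr)C=O | intermediate
3 | (E)-3-bromo-2-methylprop-2-enal | O=C/C(C)=C/Br | intermediate
4 | (E)-2-methyl-3-(tributylstannyl)prop-2-enal | O=C/C(C)=C/[Sn](CCCC)(CCCC)CCCC | intermediate
5 | 2-bromoprop-2-en-1-ol | OCC(Br)=C | starting material
6 | ethynyltrimethylsilane | C#C[Si](C)(C)C | starting material
7 | 2-methylidene-4-(trimethylsilyl)but-3-yn-1-ol | OCC(=C)C#C[Si](C)(C)C | intermediate
8 | TBS ether of 7 | C=C(CO[Si](C)(C)C(C)(C)C)C#C[Si](C)(C)C | intermediate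
9 | 1,2-dibromide of 8 | BrCC(Br)(CO[Si](C)(C)C(C)(C)C)C#C[Si](C)(C)C | intermediate
10 | (E)-1-bromo-2-(TBSO-methyl)-4-(trimethylsilyl)but-1-en-3-yne (Br cis to alkynyl) | C[Si](C)(C)C#C/C(CO[Si](C)(C)C(C)(C)C)=C\Br | intermediate
11 | (E)-1-bromo-2-(TBSO-methyl)but-1-en-3-yne (Br cis to alkynyl) | C#C/C(CO[Si](C)(C)C(C)(C)C)=C\Br | intermediate
12 | (−)-garcinia acid, (2S,3S)-3-hydroxy-5-oxooxolane-2,3-dicarboxylic acid | OC(=O)[C@@]1(O)[C@@H](C(=O)O)OC(=O)C1 | starting material
13 | dimethyl ester of 12 | COC(=O)[C@@]1(O)[C@@H](C(=O)OC)OC(=O)C1 | intermediate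
14 | (4R)-4-methyl derivative of 13 (methyl cis to OH) | COC(=O)[C@@]1(O)[C@@H](C(=O)OC)OC(=O)[C@@H]1C | intermediate
15 | diacid of 14 | OC(=O)[C@@]1(O)[C@@H](C(=O)O)OC(=O)[C@@H]1C | intermediate
16 | O8-acetyl cis-fused cyclic anhydride of 15 | O=C1OC(=O)[C@H]2OC(=O)[C@H](C)[C@@]12OC(C)=O | intermediate
17 | lactone with 8-OAc, free C9 acid, C7-carboxyl tert-butyl ester (ester cis to C9) | OC(=O)[C@@]1(OC(C)=O)[C@@H](C(=O)OC(C)(C)C)OC(=O)[C@@H]1C | intermediate
18 | C9 acid chloride of 17 | ClC(=O)[C@@]1(OC(C)=O)[C@@H](C(=O)OC(C)(C)C)OC(=O)[C@@H]1C | intermediate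
19 | (E)-enedione aldehyde: C8 bears the (E)-3-methyl-4-oxobut-2-enoyl group | O=C/C(C)=C/C(=O)[C@@]1(OC(C)=O)[C@@H](C(=O)OC(C)(C)C)OC(=O)[C@@H]1C | intermediate
20 | (E)-3-(tert-butyldimethylsilyloxy)-N,N-dimethylbuta-1,3-dien-1-amine | CN(C)/C=C/C(=C)O[Si](C)(C)C(C)(C)C | starting material
21 | endo cycloadduct (14-NMe2 cis to CHO, 12-OTBS enol ether, C2 trans to C9) | CN(C)[C@H]1C=C(O[Si](C)(C)C(C)(C)C)C[C@H](C(=O)[C@@]2(OC(C)=O)[C@@H](C(=O)OC(C)(C)C)OC(=O)[C@@H]2C)[C@@]1(C)C=O | intermediate
22 | ring A cyclohex-2-enone (C12 ketone, C13=C14), C1 methyl and CHO, C10 acyl, free C7-carboxyl; C1, C10, C8, C17 as in target | O=C1C=C[C@](C)(C=O)[C@H](C1)C(=O)[C@@]2(OC(C)=O)[C@@H](C(=O)O)OC(=O)[C@@H]2C | intermediate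
23 | (2R)-propargylic alcohol from 22 and 11 | O=C1C=C[C@](C)([C@@H](O)C#C/C(CO[Si](C)(C)C(C)(C)C)=C\Br)[C@H](C1)C(=O)[C@@]2(OC(C)=O)[C@@H](C(=O)O)OC(=O)[C@@H]2C | intermediate
24 | 13α,14α-diol of 23 | O=C1[C@H](O)[C@H](O)[C@](C)([C@@H](O)C#C/C(CO[Si](C)(C)C(C)(C)C)=C\Br)[C@H](C1)C(=O)[C@@]2(OC(C)=O)[C@@H](C(=O)O)OC(=O)[C@@H]2C | intermediate
25 | 2,13-diacetate of 24, 14-OH free | O=C1[C@H](OC(C)=O)[C@H](O)[C@](C)([C@@H](OC(C)=O)C#C/C(CO[Si](C)(C)C(C)(C)C)=C\Br)[C@H](C1)C(=O)[C@@]2(OC(C)=O)[C@@H](C(=O)O)OC(=O)[C@@H]2C | intermediate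
26 | N-acyloxyphthalimide ester of 25 | O=C1[C@H](OC(C)=O)[C@H](O)[C@](C)([C@@H](OC(C)=O)C#C/C(CO[Si](C)(C)C(C)(C)C)=C\Br)[C@H](C1)C(=O)[C@@]2(OC(C)=O)[C@@H](C(=O)ON3C(=O)c4ccccc4C3=O)OC(=O)[C@@H]2C | intermediate
27 | briarane macrocycle: 3-yne, 5E-ene, 9,12-dione, 2,8,13-triacetate, 14-OH, 16-OTBS; C1, C2, C7, C8, C10, C13, C14, C17 as in target | CC(=O)O[C@H]1C(=O)C[C@@H]2C(=O)[C@@]3(OC(C)=O)[C@H](/C=C(CO[Si](C)(C)C(C)(C)C)\C#C[C@H](OC(C)=O)[C@@]2(C)[C@H]1O)OC(=O)[C@@H]3C | intermediate
28 | 11(20)-methylidene derivative of 27 | CC(=O)O[C@H]1C(=O)C(=C)[C@@H]2C(=O)[C@@]3(OC(C)=O)[C@H](/C=C(CO[Si](C)(C)C(C)(C)C)\C#C[C@H](OC(C)=O)[C@@]2(C)[C@H]1O)OC(=O)[C@@H]3C | intermediate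
29 | (9S,12S)-diol still carrying the 8-acetate | CC(=O)O[C@H]1[C@@H](O)C(=C)[C@@H]2[C@H](O)[C@@]3(OC(C)=O)[C@H](/C=C(CO[Si](C)(C)C(C)(C)C)\C#C[C@H](OC(C)=O)[C@@]2(C)[C@H]1O)OC(=O)[C@@H]3C | intermediate
30 | 2,9,13-triacetate 8,12,14-triol with 11(20)-ene and 3-yne | CC(=O)O[C@H]1[C@@H](O)C(=C)[C@@H]2[C@H](OC(C)=O)[C@@]3(O)[C@H](/C=C(CO[Si](C)(C)C(C)(C)C)\C#C[C@H](OC(C)=O)[C@@]2(C)[C@H]1O)OC(=O)[C@@H]3C | intermediate
31 | 11α,20-epoxide of 30 | CC(=O)O[C@H]1[C@@H](O)[C@]2(CO2)[C@@H]2[C@H](OC(C)=O)[C@@]3(O)[C@H](/C=C(CO[Si](C)(C)C(C)(C)C)\C#C[C@H](OC(C)=O)[C@@]2(C)[C@H]1O)OC(=O)[C@@H]3C | intermediate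
32 | 16-O-TBS juncin Q | CC(=O)O[C@H]1[C@@H](O)[C@]2(CO2)[C@@H]2[C@H](OC(C)=O)[C@@]3(O)[C@H](/C=C(CO[Si](C)(C)C(C)(C)C)\C=C/[C@H](OC(C)=O)[C@@]2(C)[C@H]1O)OC(=O)[C@@H]3C | intermediate
33 | juncin Q (1R,2S,7S,8S,9S,10S,11R,12R,13R,14R,17R; 3Z,5E) | CC(=O)O[C@H]1[C@@H](O)[C@]2(CO2)[C@@H]2[C@H](OC(C)=O)[C@@]3(O)[C@H](/C=C(CO)\C=C/[C@H](OC(C)=O)[C@@]2(C)[C@H]1O)OC(=O)[C@@H]3C | target

**Totals**
- Total step count: 22.
- Longest linear sequence: 16 steps (steps 7–22, from garcinia acid).

**Steps most likely to fail**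

Step 17 (the new electrochemical ring closure) may give hydrodecarboxylation or oligomers instead of the ring. The fallback keeps only known reactions and moves the ring closure to C2–C3. It sets out from 22, whose phthalimide ester is coupled intermolecularly with bromide 10 under the established nickel‑electrocatalytic conditions to give the C7‑alkenylated aldehyde F1. NIS/AgF converts F1 into the iodoalkyne F2. A high‑dilution CrCl2/NiCl2 Nozaki–Hiyama–Kishi reaction of the iodoalkyne with the C2 aldehyde closes the ring to the macrocyclic propargylic alcohol F3. OsO4/NMO then gives the 2,13,14‑triol F4, and Ac2O/pyridine brings the material back to the route at 27.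

Step 13 (Diels–Alder) carries the least secure prediction, namely its facial sense. A competing rotamer, in which C9=O eclipses C8–C7, would expose the opposite face. If that face is favoured, the fallback changes the alkene geometry so that the same face gives the correct C1. It sets out from 19, which is photoisomerised (thioxanthone, 405 nm) to the (Z)‑enedione aldehyde F5. Cycloaddition with 20 and CF3CO2H treatment give the 10‑epimeric cis enone acid F6. DBU then equilibrates C10, which is α to the C9 ketone, with recycling of unchanged F6, and the material returns to the route at 22.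

Step 19 (double reduction with acetyl shift) may leave the hindered C9 ketone untouched or may transpose the lactone. The fallback separates the two reductions and changes their order relative to the epoxidation. It sets out from 28, and NaBH4/CeCl3·7H2O held at −78 °C reduces only C12 to give the 12α‑ol 9‑ketone F7. VO(acac)2/tBuOOH gives the epoxy ketone F8. Zn(BH4)2 in Et2O then reduces C9, imidazole completes the O8‑to‑O9 acetyl shift, and the material returns to the route at 31.

**Further compounds**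
F1 | step 17 | C7-alkenylated ring A enone aldehyde with silylated alkyne | O=C1C=C[C@](C)(C=O)[C@H](C1)C(=O)[C@@]2(OC(C)=O)[C@H](/C=C(CO[Si](C)(C)C(C)(C)C)\C#C[Si](C)(C)C)OC(=O)[C@@H]2C
F2 | step 17 | iodoalkyne from F1 | O=C1C=C[C@](C)(C=O)[C@H](C1)C(=O)[C@@]2(OC(C)=O)[C@H](/C=C(CO[Si](C)(C)C(C)(C)C)\C#CI)OC(=O)[C@@H]2C
F3 | step 17 | macrocyclic (2R)-propargylic alcohol with ring A enone | O=C1C[C@@H]2C(=O)[C@@]3(OC(C)=O)[C@H](/C=C(CO[Si](C)(C)C(C)(C)C)\C#C[C@H](O)[C@@]2(C)C=C1)OC(=O)[C@@H]3C
F4 | step 17 | macrocyclic 2,13,14-triol | O[C@H]1C(=O)C[C@@H]2C(=O)[C@@]3(OC(C)=O)[C@H](/C=C(CO[Si](C)(C)C(C)(C)C)\C#C[C@H](O)[C@@]2(C)[C@H]1O)OC(=O)[C@@H]3C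
F5 | step 13 | (Z)-enedione aldehyde | O=C/C(C)=C\C(=O)[C@@]1(OC(C)=O)[C@@H](C(=O)OC(C)(C)C)OC(=O)[C@@H]1C
F6 | step 13 | 10-epimer of 22 (C2 cis to C9) | O=C1C=C[C@](C)(C=O)[C@@H](C1)C(=O)[C@@]2(OC(C)=O)[C@@H](C(=O)O)OC(=O)[C@@H]2C
F7 | step 19 | 12α-ol 9-ketone 8-acetate | CC(=O)O[C@H]1[C@@H](O)C(=C)[C@@H]2C(=O)[C@@]3(OC(C)=O)[C@H](/C=C(CO[Si](C)(C)C(C)(C)C)\C#C[C@H](OC(C)=O)[C@@]2(C)[C@H]1O)OC(=O)[C@@H]3C
F8 | step 19 | 11α,20-epoxy 9-ketone 8-acetate | CC(=O)O[C@H]1[C@@H](O)[C@]2(CO2)[C@@H]2C(=O)[C@@]3(OC(C)=O)[C@H](/C=C(CO[Si](C)(C)C(C)(C)C)\C#C[C@H](OC(C)=O)[C@@]2(C)[C@H]1O)OC(=O)[C@@H]3C
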